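**Retrosynthetic overview**
- Target ⇒ fully unprotected 2'-hydroxychalcone. Open O1–C2 of ring C (retro 6-endo-trig oxa-Michael). In the forward direction this is the chalcone→flavanone isomerisation, run with a legume chalcone isomerase as the last step, and it sets C2 as (S).
- Chalcone ⇒ resacetophenone + 5-prenylisovanillin. Disconnect Cα=Cβ (Claisen–Schmidt condensation without protecting groups).
- 5-Prenylisovanillin ⇒ 5-bromoisovanillin + prenylstannane (Stille coupling). 5-Bromoisovanillin ⇒ 5-bromoprotocatechualdehyde (acidity-controlled mono-O-methylation).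
- Ring order: rings A and B are bought. Ring C is the only ring formed, and it is formed last, so the base-labile C2 centre sees no further chemistry.

Assumption: recombinant Medicago sativa chalcone isomerase (MsCHI, type II, His-tagged, from E. coli carrying a purchased synthetic gene) is treated as a catalyst whose routine expression is not counted as a synthetic step, and 5-bromoprotocatechualdehyde is bought as a catalogue compound.

**Step 1**
Reactants: 1 3-bromo-4,5-dihydroxybenzaldehyde
Product: 2 3-bromo-5-hydroxy-4-methoxybenzaldehyde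
Conditions: MeI (1.2 equiv), Li2CO3 (1.2 equiv), DMF, 45 °C, 16 h
Reagents that add atoms: iodomethane (MeI), CI
Why: Williamson O-methylation under pKa control, in which the 4-OH (para to CHO, ortho to Br) is far more acidic than the 5-OH, so the weak base forms only the 4-phenoxide, MeI caps it, and the future 3'-OH stays free; no stereocentre is involved.

**Step 2**
Reactants: 2 3-bromo-5-hydroxy-4-methoxybenzaldehyde, 3 tributyl(3-methylbut-2-en-1-yl)stannane (1.3 equiv)
Product: 4 3-hydroxy-4-methoxy-5-(3-methylbut-2-en-1-yl)benzaldehyde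
Conditions: Pd(PPh3)4 (5 mol %), DMF, 90 °C, 14 h, Ar
Reagents that add atoms: none
Why: Migita–Kosugi–Stille coupling, whose neutral conditions tolerate the free phenol and the aldehyde (prenyl-boron or prenyl-zinc reagents would add to CHO), and reductive elimination from the less hindered primary σ-prenyl-Pd terminus gives the linear prenyl arene; no stereocentre is involved.

**Step 3**
Reactants: 4 3-hydroxy-4-methoxy-5-(3-methylbut-2-en-1-yl)benzaldehyde, 5 1-(2,4-dihydroxyphenyl)ethan-1-one
Product: 7 (E)-1-(2,4-dihydroxyphenyl)-3-[3-hydroxy-4-methoxy-5-(3-methylbut-2-en-1-yl)phenyl]prop-2-en-1-one, via racemic aldol adduct 6 (not isolated)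
Conditions: KOH (50% aq, 12 equiv), EtOH, N2, 0 °C → rt, 48 h; then cold 1 M HCl to pH 5; recrystallise
Reagents that add atoms: none
Why: Claisen–Schmidt condensation (crossed aldol, then E1cB dehydration), which works here because the aldehyde cannot enolise, its phenoxide is meta to CHO and so does not quench the electrophile, the strong base holds the product as the open chalcone phenoxide, and the conjugated E-alkene is the thermodynamic outcome.

**Step 4**
Reactants: 7 (E)-1-(2,4-dihydroxyphenyl)-3-[3-hydroxy-4-methoxy-5-(3-methylbut-2-en-1-yl)phenyl]prop-2-en-1-one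
Product: 8 erylatissin C, (2S)-7-hydroxy-2-[3-hydroxy-4-methoxy-5-(3-methylbut-2-en-1-yl)phenyl]-2,3-dihydro-4H-chromen-4-one
Conditions: MsCHI (about 0.1 mol %, clarified lysate or purified), 7 fed to 1 mM, 50 mM K-phosphate pH 7.2/DMSO 9:1, 25 °C, 2 h; adjust to pH 5.5, EtOAc extraction, SiO2 (residual 7 recovered)
Reagents that add atoms: none
Why: Proposed new method: a type II chalcone isomerase, whose native reaction is the 6-endo-trig oxa-Michael closure of the 6'-deoxychalcone isoliquiritigenin to (2S)-liquiritigenin, should accept 7 because 7 carries the same 2',4'-dihydroxy A ring and enone that the active-site hydrogen-bond network binds, while the altered B ring is expected to point toward the open mouth of the cleft (B-ring variants such as butein and 2',4'-dihydroxychalcone are turned over); the enzyme holds the 2'-oxyanion over one face of Cβ so that C2 forms as (S) (O > aryl > CH2 > H, the same descriptor as liquiritigenin), the uncatalysed closure of chelated 6'-deoxychalcones is slow at this pH so little racemic background is expected, the equilibrium favours the flavanone, and the closest known reaction type is the CHI-catalysed intramolecular oxa-Michael addition of natural chalcones.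

**Compound list**
1 | 3-bromo-4,5-dihydroxybenzaldehyde (5-bromoprotocatechualdehyde) | O=Cc1cc(O)c(O)c(Br)c1 | starting material
2 | 3-bromo-5-hydroxy-4-methoxybenzaldehyde (5-bromoisovanillin) | COc1c(O)cc(C=O)cc1Br | intermediate
3 | tributyl(3-methylbut-2-en-1-yl)stannane (prenyltributyltin) | CCCC[Sn](CCCC)(CCCC)CC=C(C)C | starting material
4 | 3-hydroxy-4-methoxy-5-(3-methylbut-2-en-1-yl)benzaldehyde (5-prenylisovanillin) | COc1c(O)cc(C=O)cc1CC=C(C)C | intermediate
5 | 1-(2,4-dihydroxyphenyl)ethan-1-one (resacetophenone) | CC(=O)c1ccc(O)cc1O | starting material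
6 | 1-(2,4-dihydroxyphenyl)-3-hydroxy-3-[3-hydroxy-4-methoxy-5-(3-methylbut-2-en-1-yl)phenyl]propan-1-one (racemic aldol adduct, not isolated) | COc1c(O)cc(C(O)CC(=O)c2ccc(O)cc2O)cc1CC=C(C)C | intermediate
7 | (E)-1-(2,4-dihydroxyphenyl)-3-[3-hydroxy-4-methoxy-5-(3-methylbut-2-en-1-yl)phenyl]prop-2-en-1-one (2',4',3-trihydroxy-4-methoxy-5-prenylchalcone) | COc1c(O)cc(/C=C/C(=O)c2ccc(O)cc2O)cc1CC=C(C)C | intermediate
8 | erylatissin C, (2S)-7-hydroxy-2-[3-hydroxy-4-methoxy-5-(3-methylbut-2-en-1-yl)phenyl]-2,3-dihydro-4H-chromen-4-one | COc1c(O)cc([C@@H]2CC(=O)c3ccc(O)cc3O2)cc1CC=C(C)C | target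

**Totals**
- Total step count: 4.
- Longest linear sequence: 4 (1 → 2 → 4 → 7 → 8).
- No protecting groups are used.

**Steps most likely to fail**

Step 4 (the enzyme may not accept the bulky, lipophilic B ring, or 7 may be too insoluble).
- The fallback sets out from 7 and comes back at 8, and replaces catalyst control by resolution with recycling.
- The chalcone is closed without stereocontrol (NaOAc, EtOH–H2O, reflux, thermodynamic oxa-Michael) to racemic erylatissin C F1.
- F1 is separated by preparative SFC on an immobilised amylose tris(3,5-dimethylphenylcarbamate) phase into 8 and (2R)-erylatissin C F2.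
- F2 is returned to the same NaOAc equilibration, where it opens to 7 and re-closes, and is resolved again.

Step 3 (slow condensation of poly-phenoxides, low conversion, Cannizzaro loss of 4).
- The fallback sets out from 4 and 5 and comes back at 7, and changes to a protected-phenol strategy.
- 5 is protected at its non-chelated 4-OH (MOMCl, K2CO3, acetone, rt) to 1-[2-hydroxy-4-(methoxymethoxy)phenyl]ethan-1-one F3.
- 4 is protected (MOMCl, i-Pr2NEt, CH2Cl2) to 4-methoxy-3-(methoxymethoxy)-5-prenylbenzaldehyde F4.
- Only the chelated 2'-phenoxide now remains, so KOH/EtOH at rt condenses the two quickly through the bis-MOM aldol adduct F5 to the bis-MOM chalcone F6.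
- 3 M HCl/MeOH at 45 °C removes both acetals and gives 7. The prenyl group has no ortho OH to cyclise onto.

Step 2 (α/γ scrambling to the reverse-prenyl isomer, protodestannylation by the phenol, sluggish oxidative addition).
- The fallback sets out from 2 and comes back at 4, and builds the prenyl group in two stages so that no regiochemical ambiguity exists.
- Stille coupling with allyltributylstannane (Pd(PPh3)4, DMF, 90 °C) gives 3-allyl-5-hydroxy-4-methoxybenzaldehyde F7.
- Olefin cross-metathesis of F7 with excess 2-methylbut-2-ene (Grubbs II, 3 mol %, CH2Cl2, 40 °C) then gives 4.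

**Further compounds**
F1 | step 4 | racemic erylatissin C, rac-7-hydroxy-2-[3-hydroxy-4-methoxy-5-(3-methylbut-2-en-1-yl)phenyl]-2,3-dihydro-4H-chromen-4-one | COc1c(O)cc(C2CC(=O)c3ccc(O)cc3O2)cc1CC=C(C)C
F2 | step 4 | (2R)-erylatissin C, (2R)-7-hydroxy-2-[3-hydroxy-4-methoxy-5-(3-methylbut-2-en-1-yl)phenyl]-2,3-dihydro-4H-chromen-4-one | COc1c(O)cc([C@H]2CC(=O)c3ccc(O)cc3O2)cc1CC=C(C)C
F3 | step 3 | 1-[2-hydroxy-4-(methoxymethoxy)phenyl]ethan-1-one | CC(=O)c1ccc(OCOC)cc1O
F4 | step 3 | 4-methoxy-3-(methoxymethoxy)-5-(3-methylbut-2-en-1-yl)benzaldehyde | COCOc1cc(C=O)cc(CC=C(C)C)c1OC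
F5 | step 3 | bis-MOM aldol adduct, 3-hydroxy-1-[2-hydroxy-4-(methoxymethoxy)phenyl]-3-[4-methoxy-3-(methoxymethoxy)-5-(3-methylbut-2-en-1-yl)phenyl]propan-1-one (racemic, not isolated) | COCOc1cc(C(O)CC(=O)c2ccc(OCOC)cc2O)cc(CC=C(C)C)c1OC
F6 | step 3 | bis-MOM chalcone, (E)-1-[2-hydroxy-4-(methoxymethoxy)phenyl]-3-[4-methoxy-3-(methoxymethoxy)-5-(3-methylbut-2-en-1-yl)phenyl]prop-2-en-1-one | COCOc1cc(/C=C/C(=O)c2ccc(OCOC)cc2O)cc(CC=C(C)C)c1OC
F7 | step 2 | 3-allyl-5-hydroxy-4-methoxybenzaldehyde | COc1c(O)cc(C=O)cc1CC=C
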